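Atom numbering used throughout: C1 prenyl bridgehead, C2 C–OMe, C3 C–benzoyl, C4 enone carbonyl, C5 lavandulyl bridgehead, C6 CH2, C7 CH–prenyl, C8 CMe2, C9 bridging carbonyl. Ring A is C1–C8–C7–C6–C5–C9 and ring B is C1–C2–C3–C4–C5–C9. "Exo" at C7 means the face of ring A turned away from ring B. Compound numbers 1–29 are those of the steps and of the compound list.

## Analysis of the target

Compound 29 is the C2 methyl enol ether of a bicyclo[3.3.1]nonane-2,4,9-trione: ring A is a cyclohexanone holding the gem-dimethyl carbon C8 and the prenylated methine C7, and ring B is a 3-benzoylated β-methoxy enone that shares the C9 ketone bridge. Both bridgeheads are quaternary (prenyl on C1, lavandulyl on C5), and C1 is bonded directly to the quaternary C8. There are four stereocentres: C1 and C5 are tied to each other by the bicycle and amount to one element of absolute configuration (1R,5R); C7 (R) carries its prenyl group exo, that is equatorial on chair ring A and cis to both bridgehead side chains; the lavandulyl methine (R) is insulated from the core by a CH2 group and cannot be induced from it. The sensitive functions are four electron-rich side-chain alkenes (acid, electrophilic oxidants, radicals and metathesis catalysts all find them), the vinylogous methyl ester (hydrolysis would erase the position of the methyl group) and the 1,3-dicarbonyl arrays around C5 and C3 (retro-Claisen cleavage by nucleophiles). The hard points are the two quaternary bridgeheads flanking C9, the C1–C8 bond between fully substituted carbons, the exo configuration at C7, and the need for the methyl group on the C2 oxygen and not on the C4 oxygen. The plan rests on one observation: stripped to C1, C9, C5, C4, C3 and C2, ring B is a 2-substituted 1,3-dimethoxybenzene at the dihydro level, with a mirror plane through C1 and C4 that exchanges C9 with C2 and C5 with C3. The enol ether bonds C5=C9 and C3=C2 of that diene are therefore enantiotopic, and the one that is not used survives as the C2–OMe group of 29.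

## Retrosynthetic reasoning

C3–benzoyl. The bond between C3 and the benzoyl carbon of 29 is cut first, giving vinylogous ester 27 and acid chloride 28. It is made last because the 3-acyl β-methoxy enone is the most base- and nucleophile-labile array of the molecule. Once both bridgeheads are quaternary, C3–H is the only acidic C–H left, so the forward step is a vinyl lithiation followed by C-acylation.

C5–lavandulyl. Cutting the C5–CH2 bond of 27 gives the bridgehead C–H compound 23 and the triflate 26. In 23 the C5–H lies between the C4 and C9 carbonyls and is the most acidic site. The side-chain stereocentre cannot be induced by the core, so it is brought in intact from (S)-alcohol 25, obtained by resolution of racemic 24. The forward step must alkylate a bridgehead carbanion with a β-branched primary electrophile, hence the triflate.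

C1–prenyl. Cutting the C1–CH2 bond of 23 leads to 19 and bromide 21 by way of the silyl-blocked compounds 22 and 20. Compound 19 has three removable protons (C5 before C3 before C1). Silicon parks C5 and C3 so that only C1 can react, and the most reactive alkylating agent is paired with the most hindered carbanion. The forward step must deprotonate the bridgehead next to C8 and alkylate it on carbon.

Prenyl double bond at C7 and oxygen at C4. The trisubstituted alkene of 19 is traced to the allyl group of 18 (cross-metathesis), and the C4 carbonyl of 18 to the allylic CH2 of enol ether 16. The order matters: the allylic oxidation is run while the only side-chain alkene is a terminal allyl group, which is far less oxidisable than prenyl. The oxidation also turns the acid-labile enol ether into a robust vinylogous ester and creates the acidity needed at C5, C3 and C1.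

C7–allyl. Cutting the C7–CH2 bond of 16 leads back through 15, 14 and xanthate 13 to alcohol 12, ketone 11, 10 and dione 9. The exo configuration results when carbon, not hydrogen, arrives at a trigonal C7 from its only open face. Hydride or hydrogen delivered to a C7 that already carried the chain would come from the same face and leave the chain endo. A C7 radical trapped by an allyl donor meets this requirement. The two ketones of 9 must be told apart: C7 is enolisable and C9 is not, so C7 is masked as its enolate while C9 is reduced, silylated and restored after the radical step.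

C5–C6 (key disconnection). Cutting C5–C6 of 9 and reinstating the C6–C9 bond gives cyclopropane 8, which comes from the achiral diazo ketone 7 by carbene addition to one of its two enantiotopic enol ethers. This is the cut that exploits the hidden symmetry: one catalytic event makes the bicycle, fixes both bridgeheads and decides which oxygen stays methylated. The forward reaction must select one enol ether and then break only the donor–acceptor bond of the cyclopropane.

Precursor. The acyl–CH bond of 7 is traced to acid 5 (acid chloride 6 plus a one-carbon diazo unit). The diene 5 is the dissolving-metal reduction product of arene 4, which comes from ester 3 by hydrolysis. The aryl–C8 bond of 3 is made by arylation of the enolate of 2 with bromide 1, which installs the quaternary C8 in one step from two commercial compounds.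

## Alternatives that were turned down

Alternative 1: The C1–C9 and C3–C4 bonds are cut, so that C5 becomes a malonate carbon. In the forward direction the dianion of an open-chain benzoyl diketone A2 attacks the two ester groups on C5 in turn (double Dieckmann) to give the enolised 3-benzoyl trione A1.
- For: both rings and the benzoyl group arrive in one operation, and the route is more convergent than the chosen one and shorter after its key step.
- Against: A1 is the free enol, and its methylation gives the C2–OMe and C4–OMe ethers, whereas the target is one of them.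
- Against: the two ester groups on C5 are diastereotopic, so the first ring closure must both choose one of them and form a quaternary bridgehead at the hindered C1, under reversible conditions that also allow retro-Claisen opening.
- Against: A2 must already hold the C7 and lavandulyl centres and the C8–C1 junction, built linearly.
- Comparison: the chosen route needs more steps after its key step, but it fixes the enol ether regiochemistry by construction and sets the bridgeheads with a catalyst and not by diastereoselection in an equilibrium.

Alternative 2: The two C–CH2(prenyl) bonds at C7 and at the lavandulyl methine are cut, using the fact that C5 carries two arms of the same constitution and configuration. In the forward direction the bis(enolate) of the C2-symmetric bis(imide) A4 is prenylated twice in one flask to give A3.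
- For: auxiliary-controlled enolate alkylation is among the most reliable ways to set such centres.
- For: it sets the remote side-chain centre, which the chosen route must import by resolution, and it sets C7 without a radical step. On these two centres it is the stronger plan.
- Against: no ring and no bridgehead is formed.
- Against: the two identical arms must then be differentiated (one acyl group to isopropenyl, the other to C8 with two methyl groups and a bond to C1), and mono-functionalisation is limited statistically.
- Against: the whole bicycle, both quaternary bridgeheads and the benzoylated enol ether remain to be made, and two equivalents of auxiliary are consumed.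
- Comparison: the chosen route offers the complete core and its absolute configuration from one catalytic step.

Alternative 3: The C5–C6 and C7–C8 bonds are cut. In the forward direction a chiral copper Lewis acid catalyses the Diels–Alder reaction of silyl dienol ether A6 with acryloyl oxazolidinone A7 to give cyclohexene A5.
- For: it is catalytic, it sets C7 directly, and it delivers ring A with the gem-dimethyl carbon and an enol silane handle at C9=C1. On C7 it is clearly better than the chosen route, which spends eight steps on that centre.
- Against: the diene terminus C8 of A6 is fully substituted, so one methyl group is necessarily cis on the diene; this disfavours the s-cis conformer and slows the cycloaddition.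
- Against: only one stereocentre is set, and the C7 acyl group must be reduced and extended to prenyl.
- Against: ring B and both quaternary bridgeheads remain, with C5 still a CH2 group.
- Comparison: the chosen route closes the bicycle and fixes both bridgeheads at once, and pays for that at C7.

Key step: step 5

Remarks on the chemistry (assumptions):
- The (S,S)-ligand is taken to give the (1R,5R) series in step 5; if a test run shows the opposite sense, the (R,R)-ligand is used and nothing else changes.
- The carbinol centres at C9 (10–15) and C7 (12, 13) are removed again; they are written without descriptor and either epimer, or the mixture, is carried on.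
- Enolates and lithio derivatives made and consumed in one flask are treated as conjugate bases of the numbered compounds and carry no numbers of their own.
- The lipase in step 18 is taken to acylate the (R)-alcohol faster; if the preference is reversed, 25 is obtained from the ester fraction by methanolysis.
- Names of bicyclic compounds use the atom numbering of the target.

## Route

Step 1
Reactants: 1 2-bromo-1,3-dimethoxybenzene; 2 methyl isobutyrate
Product: 3 methyl 2-(2,6-dimethoxyphenyl)-2-methylpropanoate
Conditions: LiNCy2 (from Cy2NH, n-BuLi), Pd(dba)2 (2 mol %, zerovalent palladium), P(t-Bu)3 (2 mol %), toluene, rt → 60 °C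
Reagents that add atoms: none
Why: Palladium-catalysed α-arylation of an ester enolate (oxidative addition of 1 to zerovalent palladium, transmetalation with the lithium enolate of 2, reductive elimination); the bulky trialkylphosphine with the hindered amide base is the combination suited to α,α-disubstituted esters, and the two small ortho-methoxy groups should be tolerated.

Step 2
Reactants: 3 methyl 2-(2,6-dimethoxyphenyl)-2-methylpropanoate
Product: 4 2-(2,6-dimethoxyphenyl)-2-methylpropanoic acid
Conditions: KOH, EtOH–H2O, reflux; then aq. HCl
Reagents that add atoms: potassium hydroxide, [K+].[OH-]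
Why: Saponification of a hindered, non-enolisable ester; forcing conditions are acceptable because nothing else in 3 is base-sensitive.

Step 3
Reactants: 4 2-(2,6-dimethoxyphenyl)-2-methylpropanoic acid
Product: 5 2-(2,6-dimethoxycyclohexa-2,5-dien-1-yl)-2-methylpropanoic acid
Conditions: Li, NH3 (l), THF, t-BuOH, −78 → −33 °C; NH4Cl; then NaH2PO4 buffer (pH about 5), 0 °C, rapid extraction; used at once
Reagents that add atoms: none
Why: Birch reduction: the carboxylate is inert, and the two methoxy groups direct protonation to the alkyl-bearing carbon and to the carbon para to it, which gives the unconjugated diene with both methoxy groups on double bonds; the buffered cold work-up should keep the bis(enol ether) intact.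

Step 4
Reactants: 5 2-(2,6-dimethoxycyclohexa-2,5-dien-1-yl)-2-methylpropanoic acid
Product: 7 1-diazo-3-(2,6-dimethoxycyclohexa-2,5-dien-1-yl)-3-methylbutan-2-one, via acid chloride 6 (not isolated)
Conditions: 1-chloro-N,N,2-trimethylprop-1-en-1-amine, CH2Cl2, 0 °C; then CH2N2, Et3N, Et2O, 0 °C
Reagents that add atoms: diazomethane, C=[N+]=[N-] (the chlorine of intermediate 6 comes from 1-chloro-N,N,2-trimethylprop-1-en-1-amine, CC(C)=C(Cl)N(C)C)
Why: Acid chloride formation under neutral conditions (the α-chloroenamine gives the chloride and an amide, no HCl), then acylation of diazomethane with Et3N taking up the HCl, so the enol ethers never meet acid; the quaternary α-carbon rules out ketene formation.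

Step 5
Reactants: 7 1-diazo-3-(2,6-dimethoxycyclohexa-2,5-dien-1-yl)-3-methylbutan-2-one
Product: 9 (1R,5R)-2-methoxy-8,8-dimethylbicyclo[3.3.1]non-2-ene-7,9-dione, via methoxycyclopropyl ketone 8 (not isolated)
Conditions: (CuOTf)2·C6H6 (5 mol %, monovalent copper), 2,2′-(propane-2,2-diyl)bis[(4S)-4-tert-butyl-4,5-dihydro-1,3-oxazole] (12 mol %), toluene, rt, slow addition of 7; then 0.5 M aq. HCl, THF, 0 °C, short contact, NaHCO3 quench
Reagents that add atoms: water, O
Why: The monovalent copper–bis(oxazoline) complex expels N2 from 7 to give an electrophilic copper carbene at C6, which adds to the nucleophilic C5=C9 enol ether in an asynchronous [2+1] step to give the cis-fused cyclopropane 8; this is the catalytic asymmetric intramolecular cyclopropanation of an α-diazo ketone by an enol ether, a known reaction class. The addition closes the cyclopropane and a cyclopentanone (C6–C7–C8–C1–C9) by attack through a three-atom tether on the near alkene carbon, the bicyclo[3.1.0]hexan-2-one mode that diazo ketones prefer, helped by the gem-dimethyl group at C8. In 8 the C6–C9 bond joins the methoxy-bearing donor carbon to the carbon α to the C7 ketone, so protonation of that ketone breaks only this push–pull bond to an oxocarbenium ion at C9 and the C7 enol, and water turns them into the two ketones of 9 with loss of methanol. Because C6 stays bonded to C5, the five-membered ring is expanded to the six-membered ring A, a net union of C6 with the far carbon of the enol ether that a direct ionic closure would not give. C5 and C1 become stereogenic in the same event: the chiral ligand on copper chooses between the enantiotopic C5=C9 and C3=C2 bonds of the mirror-symmetric diene, and the tether forces cis fusion, so that choice fixes both bridgeheads, while the two further centres of 8 (C6, C9) vanish on opening. The step needs enantiotopic group selection (ligand), cyclopropanation over C–H insertion or carbene dimerisation (most electron-rich π bond, five-ring transition state, slow addition) and survival of the second enol ether in the acid quench (cold, dilute, brief; after opening, its protonation is slowed by the adjacent C9 carbonyl).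

Step 6
Reactants: 9 (1R,5R)-2-methoxy-8,8-dimethylbicyclo[3.3.1]non-2-ene-7,9-dione
Product: 10 9-hydroxy-2-methoxy-8,8-dimethylbicyclo[3.3.1]non-2-en-7-one (bridgeheads as in 9; C9 epimer open)
Conditions: LiN(SiMe3)2, THF, −78 °C; then LiAlH(Ot-Bu)3, −78 → 0 °C; aq. NH4Cl
Reagents that add atoms: none
Why: Protection of a ketone as its enolate: only the C7 ketone has an enolisable α-CH2 (C6), the bridging C9 ketone cannot enolise, so after deprotonation the hydride reduces C9 alone and the quench returns the C7 ketone; the new C9 centre is temporary.

Step 7
Reactants: 10 9-hydroxy-2-methoxy-8,8-dimethylbicyclo[3.3.1]non-2-en-7-one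
Product: 11 9-(tert-butyldimethylsilyloxy)-2-methoxy-8,8-dimethylbicyclo[3.3.1]non-2-en-7-one
Conditions: t-BuMe2SiOTf, 2,6-lutidine, CH2Cl2, −78 → −20 °C
Reagents that add atoms: tert-butyldimethylsilyl triflate, CC(C)(C)[Si](C)(C)OS(=O)(=O)C(F)(F)F
Why: Silylation of a hindered secondary alcohol with a silyl triflate; excess base keeps the enol ether away from acid, and at low temperature the alcohol reacts before the ketone can be enol-silylated.

Step 8
Reactants: 11 9-(tert-butyldimethylsilyloxy)-2-methoxy-8,8-dimethylbicyclo[3.3.1]non-2-en-7-one
Product: 12 9-(tert-butyldimethylsilyloxy)-2-methoxy-8,8-dimethylbicyclo[3.3.1]non-2-en-7-ol (C7 epimer open)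
Conditions: NaBH4, MeOH, 0 °C → rt; chromatography on Et3N-washed silica
Reagents that add atoms: none
Why: Borohydride reduction of the only ketone left; the configuration of the C7 carbinol does not matter because C7 becomes a radical, and basic handling prevents acid-catalysed addition of the alcohol to the enol ether across the ring.

Step 9
Reactants: 12 9-(tert-butyldimethylsilyloxy)-2-methoxy-8,8-dimethylbicyclo[3.3.1]non-2-en-7-ol
Product: 13 O-[9-(tert-butyldimethylsilyloxy)-2-methoxy-8,8-dimethylbicyclo[3.3.1]non-2-en-7-yl] S-methyl carbonodithioate
Conditions: NaH, THF, 0 °C; CS2; MeI, rt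
Reagents that add atoms: carbon disulfide, S=C=S; iodomethane, CI
Why: Xanthate formation (alkoxide addition to CS2, then S-methylation), the standard radical precursor for hindered secondary alcohols; the sequence is basic throughout.

Step 10
Reactants: 13 O-[9-(tert-butyldimethylsilyloxy)-2-methoxy-8,8-dimethylbicyclo[3.3.1]non-2-en-7-yl] S-methyl carbonodithioate
Product: 14 7-exo-allyl-9-(tert-butyldimethylsilyloxy)-2-methoxy-8,8-dimethylbicyclo[3.3.1]non-2-ene
Conditions: allylSnBu3 (excess), AIBN, benzene, 80 °C, degassed
Reagents that add atoms: allyltributylstannane, C=CC[Sn](CCCC)(CCCC)CCCC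
Why: Keck radical allylation: Bu3Sn• adds to the thiocarbonyl group, the C7 radical is released and attacks the allylstannane with loss of Bu3Sn•; the planar C7 radical can only be reached from the face turned away from ring B, whose C2=C3 unit lies under the endo face, so the new C–C bond is exo (equatorial on ring A) and H7 ends up endo, which sets C7.

Step 11
Reactants: 14 7-exo-allyl-9-(tert-butyldimethylsilyloxy)-2-methoxy-8,8-dimethylbicyclo[3.3.1]non-2-ene
Product: 15 7-exo-allyl-2-methoxy-8,8-dimethylbicyclo[3.3.1]non-2-en-9-ol
Conditions: Bu4NF, THF, rt → 50 °C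
Reagents that add atoms: none
Why: Fluoride cleavage of the silyl ether under basic conditions that leave the enol ether and the alkene untouched.

Step 12
Reactants: 15 7-exo-allyl-2-methoxy-8,8-dimethylbicyclo[3.3.1]non-2-en-9-ol
Product: 16 7-exo-allyl-2-methoxy-8,8-dimethylbicyclo[3.3.1]non-2-en-9-one
Conditions: Dess–Martin periodinane, NaHCO3, CH2Cl2, rt
Reagents that add atoms: none
Why: Dess–Martin oxidation of the secondary alcohol back to the C9 ketone, buffered for the enol ether; this clears the temporary C9 centre.

Step 13
Reactants: 16 7-exo-allyl-2-methoxy-8,8-dimethylbicyclo[3.3.1]non-2-en-9-one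
Product: 18 7-exo-allyl-2-methoxy-8,8-dimethylbicyclo[3.3.1]non-2-ene-4,9-dione, via C4 tert-butyl peroxide 17 (not isolated)
Conditions: Pd(OH)2/C (5 mol %, divalent palladium), t-BuOOH, K2CO3, CH2Cl2, 0 °C → rt
Reagents that add atoms: tert-butyl hydroperoxide, CC(C)(C)OO
Why: Allylic oxidation by a palladium/hydroperoxide radical chain: the electrophilic tert-butylperoxyl radical abstracts the C4–H, the most electron-rich and weakest C–H (its allyl radical carries the methoxy group at the terminus), the radical is trapped as peroxide 17 and base-induced Kornblum–DeLaMare elimination gives the ketone; the allylic CH2 of the side chain has no such donor, the bridgehead C1–H cannot give a planar allyl radical, and K2CO3 keeps the medium basic.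

Step 14
Reactants: 18 7-exo-allyl-2-methoxy-8,8-dimethylbicyclo[3.3.1]non-2-ene-4,9-dione
Product: 19 2-methoxy-8,8-dimethyl-7-exo-(3-methylbut-2-en-1-yl)bicyclo[3.3.1]non-2-ene-4,9-dione
Conditions: RuCl2(=CHPh)(H2IMes)(PCy3) (second-generation Grubbs catalyst, 5 mol %), 2-methylbut-2-ene (large excess), CH2Cl2, 40 °C
Reagents that add atoms: 2-methylbut-2-ene, CC=C(C)C
Why: Olefin cross-metathesis turns the terminal allyl group into prenyl; the trisubstituted, electron-poor double bond of the vinylogous ester does not take part, and no other alkene is present yet.

Step 15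
Reactants: 19 2-methoxy-8,8-dimethyl-7-exo-(3-methylbut-2-en-1-yl)bicyclo[3.3.1]non-2-ene-4,9-dione
Product: 20 2-methoxy-8,8-dimethyl-7-exo-(3-methylbut-2-en-1-yl)-3,5-bis(trimethylsilyl)bicyclo[3.3.1]non-2-ene-4,9-dione
Conditions: LiN(i-Pr)2 (2.5 equiv), Me3SiCl (present from the start), THF, −78 °C
Reagents that add atoms: chlorotrimethylsilane, C[Si](C)(C)Cl
Why: Deprotonation with in situ quench: the amide removes first the C5 bridgehead proton (between the C4 and C9 carbonyls) and then the vinylic C3 proton, and each carbanion is silylated on carbon at once, since O-silylation at C5 would need a bridgehead double bond; the hindered C1–H reacts slowest and is left.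

Step 16
Reactants: 20 2-methoxy-8,8-dimethyl-7-exo-(3-methylbut-2-en-1-yl)-3,5-bis(trimethylsilyl)bicyclo[3.3.1]non-2-ene-4,9-dione; 21 prenyl bromide (1-bromo-3-methylbut-2-ene)
Product: 22 2-methoxy-8,8-dimethyl-1,7-bis(3-methylbut-2-en-1-yl)-3,5-bis(trimethylsilyl)bicyclo[3.3.1]non-2-ene-4,9-dione
Conditions: LiN(i-Pr)2, THF, −78 → −40 °C; then 21, DMPU, −78 → 0 °C
Reagents that add atoms: none
Why: Bridgehead deprotonation and alkylation of a bicyclic β-methoxy enone: with C3 and C5 blocked, C1–H is the only proton whose carbanion can overlap with the C2=C3–C4=O system (the overlap mirrors that used at C5), and the anion is alkylated on carbon because O-alkylation would create a bridgehead double bond; the configuration at C1 is fixed by the bicycle.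

Step 17
Reactants: 22 2-methoxy-8,8-dimethyl-1,7-bis(3-methylbut-2-en-1-yl)-3,5-bis(trimethylsilyl)bicyclo[3.3.1]non-2-ene-4,9-dione
Product: 23 2-methoxy-8,8-dimethyl-1,7-bis(3-methylbut-2-en-1-yl)bicyclo[3.3.1]non-2-ene-4,9-dione (7-exo)
Conditions: Bu4NF (wet), THF, 0 °C → rt
Reagents that add atoms: none
Why: Fluoride-induced protodesilylation: both C–Si bonds are α to carbonyl groups, so the carbanions released are stabilised and are protonated by the water in the reagent; the bridgehead geometry at C5 cannot change.

Step 18
Reactants: 24 racemic lavandulol [5-methyl-2-(prop-1-en-2-yl)hex-4-en-1-ol]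
Product: 25 (S)-lavandulol [(2S)-5-methyl-2-(prop-1-en-2-yl)hex-4-en-1-ol]
Conditions: immobilised Candida antarctica lipase B, vinyl acetate, hexane, rt, run past half conversion; chromatography
Reagents that add atoms: none
Why: Lipase-catalysed kinetic resolution by enantioselective transesterification: the faster enantiomer is removed as its acetate, and driving the conversion beyond one half should leave the slower (S)-alcohol in high enantiomeric purity; the sense is checked by optical rotation.

Step 19
Reactants: 25 (S)-lavandulol
Product: 26 (2S)-5-methyl-2-(prop-1-en-2-yl)hex-4-en-1-yl trifluoromethanesulfonate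
Conditions: Tf2O, 2,6-lutidine, CH2Cl2, −78 °C; cold filtration through silica, used at once
Reagents that add atoms: triflic anhydride, O=S(=O)(OS(=O)(=O)C(F)(F)F)C(F)(F)F
Why: Sulfonylation of the primary alcohol; a triflate is chosen because the carbon to be attacked is β-branched, and low temperature with immediate use forestalls ionisation assisted by the neighbouring isopropenyl group; the stereocentre is not touched.

Step 20
Reactants: 23 2-methoxy-8,8-dimethyl-1,7-bis(3-methylbut-2-en-1-yl)bicyclo[3.3.1]non-2-ene-4,9-dione; 26 (2S)-5-methyl-2-(prop-1-en-2-yl)hex-4-en-1-yl trifluoromethanesulfonate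
Product: 27 2-methoxy-8,8-dimethyl-1,7-bis(3-methylbut-2-en-1-yl)-5-[(2R)-5-methyl-2-(prop-1-en-2-yl)hex-4-en-1-yl]bicyclo[3.3.1]non-2-ene-4,9-dione
Conditions: LiN(i-Pr)2, THF, −78 °C; then 26, −78 → −30 °C
Reagents that add atoms: none
Why: Bridgehead deprotonation at C5, the most acidic C–H of 23 (flanked by the C4 and C9 carbonyls), followed by SN2 alkylation on carbon; this deprotonation–alkylation is the established way to substitute C5 in clusianone-type enol ethers, the triflate offsets the β-branching, and neither the C5 configuration (bridgehead) nor the side-chain centre (one carbon away from the reacting CH2) can change.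

Step 21
Reactants: 27 2-methoxy-8,8-dimethyl-1,7-bis(3-methylbut-2-en-1-yl)-5-[(2R)-5-methyl-2-(prop-1-en-2-yl)hex-4-en-1-yl]bicyclo[3.3.1]non-2-ene-4,9-dione; 28 benzoyl chloride
Product: 29 (1R,5R,7R)-3-benzoyl-2-methoxy-8,8-dimethyl-1,7-bis(3-methylbut-2-en-1-yl)-5-[(2R)-5-methyl-2-(prop-1-en-2-yl)hex-4-en-1-yl]bicyclo[3.3.1]non-2-ene-4,9-dione (CNP0385193.1)
Conditions: lithium 2,2,6,6-tetramethylpiperidide (from the amine and n-BuLi), THF, −78 °C; then 28, −78 → −40 °C
Reagents that add atoms: none
Why: With both bridgeheads quaternary the vinylic C3–H between the methoxy-bearing carbon and the C4 carbonyl is the only acidic proton; the hindered, non-reducing amide lithiates it and the vinyllithium is acylated on carbon, the usual way to introduce the 3-acyl group in this family.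

## Compound list

1 | 2-bromo-1,3-dimethoxybenzene | COc1cccc(OC)c1Br | starting material
2 | methyl isobutyrate | COC(=O)C(C)C | starting material
3 | methyl 2-(2,6-dimethoxyphenyl)-2-methylpropanoate | COC(=O)C(C)(C)c1c(OC)cccc1OC | intermediate
4 | 2-(2,6-dimethoxyphenyl)-2-methylpropanoic acid | OC(=O)C(C)(C)c1c(OC)cccc1OC | intermediate
5 | 2-(2,6-dimethoxycyclohexa-2,5-dien-1-yl)-2-methylpropanoic acid | COC1=CCC=C(OC)C1C(C)(C)C(=O)O | intermediate
6 | 2-(2,6-dimethoxycyclohexa-2,5-dien-1-yl)-2-methylpropanoyl chloride | COC1=CCC=C(OC)C1C(C)(C)C(Cl)=O | intermediate (not isolated)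
7 | 1-diazo-3-(2,6-dimethoxycyclohexa-2,5-dien-1-yl)-3-methylbutan-2-one | COC1=CCC=C(OC)C1C(C)(C)C(=O)C=[N+]=[N-] | intermediate (key-step precursor)
8 | 6,9-dimethoxy-4,4-dimethyltricyclo[3.3.1.0(2,9)]non-6-en-3-one; cyclopropane C5–C6–C9 in target numbering, cis-fused | COC1=CC[C@@H]2[C@@H]3C(=O)C(C)(C)[C@H]1[C@]23OC | intermediate (not isolated)
9 | (1R,5R)-2-methoxy-8,8-dimethylbicyclo[3.3.1]non-2-ene-7,9-dione | [C@@H]12CC(=O)C(C)(C)[C@@H](C1=O)C(OC)=CC2 | intermediate (key-step product)
10 | 9-hydroxy-2-methoxy-8,8-dimethylbicyclo[3.3.1]non-2-en-7-one (C9 open) | [C@@H]12CC(=O)C(C)(C)[C@@H](C1O)C(OC)=CC2 | intermediate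
11 | 9-(tert-butyldimethylsilyloxy)-2-methoxy-8,8-dimethylbicyclo[3.3.1]non-2-en-7-one | [C@@H]12CC(=O)C(C)(C)[C@@H](C1O[Si](C)(C)C(C)(C)C)C(OC)=CC2 | intermediate
12 | 9-(tert-butyldimethylsilyloxy)-2-methoxy-8,8-dimethylbicyclo[3.3.1]non-2-en-7-ol (C7 open) | [C@@H]12CC(O)C(C)(C)[C@@H](C1O[Si](C)(C)C(C)(C)C)C(OC)=CC2 | intermediate
13 | O-[9-(tert-butyldimethylsilyloxy)-2-methoxy-8,8-dimethylbicyclo[3.3.1]non-2-en-7-yl] S-methyl carbonodithioate | [C@@H]12CC(OC(=S)SC)C(C)(C)[C@@H](C1O[Si](C)(C)C(C)(C)C)C(OC)=CC2 | intermediate
14 | 7-exo-allyl-9-(tert-butyldimethylsilyloxy)-2-methoxy-8,8-dimethylbicyclo[3.3.1]non-2-ene | [C@@H]12C[C@@H](CC=C)C(C)(C)[C@@H](C1O[Si](C)(C)C(C)(C)C)C(OC)=CC2 | intermediate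
15 | 7-exo-allyl-2-methoxy-8,8-dimethylbicyclo[3.3.1]non-2-en-9-ol | [C@@H]12C[C@@H](CC=C)C(C)(C)[C@@H](C1O)C(OC)=CC2 | intermediate
16 | 7-exo-allyl-2-methoxy-8,8-dimethylbicyclo[3.3.1]non-2-en-9-one | [C@@H]12C[C@@H](CC=C)C(C)(C)[C@@H](C1=O)C(OC)=CC2 | intermediate
17 | 7-exo-allyl-4-(tert-butylperoxy)-2-methoxy-8,8-dimethylbicyclo[3.3.1]non-2-en-9-one (C4 open) | [C@@H]12C[C@@H](CC=C)C(C)(C)[C@@H](C1=O)C(OC)=CC2OOC(C)(C)C | intermediate (not isolated)
18 | 7-exo-allyl-2-methoxy-8,8-dimethylbicyclo[3.3.1]non-2-ene-4,9-dione | [C@@H]12C[C@@H](CC=C)C(C)(C)[C@@H](C1=O)C(OC)=CC2=O | intermediate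
19 | 2-methoxy-8,8-dimethyl-7-exo-(3-methylbut-2-en-1-yl)bicyclo[3.3.1]non-2-ene-4,9-dione | [C@@H]12C[C@@H](CC=C(C)C)C(C)(C)[C@@H](C1=O)C(OC)=CC2=O | intermediate
20 | 3,5-bis(trimethylsilyl) derivative of 19 | C[Si](C)(C)[C@@]12C[C@@H](CC=C(C)C)C(C)(C)[C@@H](C1=O)C(OC)=C([Si](C)(C)C)C2=O | intermediate
21 | prenyl bromide (1-bromo-3-methylbut-2-ene) | CC(C)=CCBr | starting material
22 | 1-prenyl-3,5-bis(trimethylsilyl) compound | C[Si](C)(C)[C@@]12C[C@@H](CC=C(C)C)C(C)(C)[C@@](CC=C(C)C)(C1=O)C(OC)=C([Si](C)(C)C)C2=O | intermediate
23 | 2-methoxy-8,8-dimethyl-1,7-bis(3-methylbut-2-en-1-yl)bicyclo[3.3.1]non-2-ene-4,9-dione (7-exo) | [C@@H]12C[C@@H](CC=C(C)C)C(C)(C)[C@@](CC=C(C)C)(C1=O)C(OC)=CC2=O | intermediate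
24 | racemic lavandulol | C=C(C)C(CO)CC=C(C)C | starting material
25 | (S)-lavandulol | C=C(C)[C@H](CC=C(C)C)CO | intermediate
26 | (2S)-5-methyl-2-(prop-1-en-2-yl)hex-4-en-1-yl trifluoromethanesulfonate | C=C(C)[C@H](CC=C(C)C)COS(=O)(=O)C(F)(F)F | intermediate
27 | 5-lavandulyl compound (C3–H) | C=C(C)[C@H](CC=C(C)C)C[C@@]12C[C@@H](CC=C(C)C)C(C)(C)[C@@](CC=C(C)C)(C1=O)C(OC)=CC2=O | intermediate
28 | benzoyl chloride | O=C(Cl)c1ccccc1 | starting material
29 | (1R,5R,7R)-3-benzoyl-2-methoxy-8,8-dimethyl-1,7-bis(3-methylbut-2-en-1-yl)-5-[(2R)-5-methyl-2-(prop-1-en-2-yl)hex-4-en-1-yl]bicyclo[3.3.1]non-2-ene-4,9-dione | C=C(C)[C@H](CC=C(C)C)C[C@@]12C[C@@H](CC=C(C)C)C(C)(C)[C@@](CC=C(C)C)(C1=O)C(OC)=C(C(=O)c1ccccc1)C2=O | target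

## Step count and least certain steps

Total step count: 21. Longest linear sequence: 19 steps (steps 1–17, 20 and 21); steps 18 and 19 make the side-chain electrophile.

Step 5 (key step). Selection between the two enantiotopic enol ethers may be incomplete, because a terminal acceptor-only carbene is small and reacts through an early transition state. The carbene may also be diverted into C–H insertion or dimerisation. Over-long acid contact may hydrolyse the remaining enol ether or let it add across the ring to the C7 carbonyl.
Fallback: a more selective acceptor/acceptor carbene, setting out from acid 5 (through chloride 6) and returning at 9. The chloride is added to lithiated methyl mesityl sulfone to give the β-keto sulfone 3-(2,6-dimethoxycyclohexa-2,5-dien-1-yl)-3-methyl-1-(mesitylsulfonyl)butan-2-one F1. Diazo transfer with 4-acetamidobenzenesulfonyl azide and Et3N gives the α-diazo-β-keto sulfone F2. The same copper–bis(oxazoline) catalyst converts it into the 6-sulfonyl cyclopropane F3. The acid quench opens this to the 6-(mesitylsulfonyl) dione F4, and SmI2 in THF–MeOH at −78 °C removes the sulfonyl group to give 9.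

Step 16. Deprotonation at the hindered C1 bridgehead next to C8 may be slow or incomplete, and the carbanion may be too encumbered to be alkylated before the allylic bromide is consumed by the base.
Fallback: carbon is delivered by a radical instead, setting out from 20 and returning at 22. The C1 anion is quenched with I2, a small and very reactive electrophile, to give the 1-iodo-3,5-bis(trimethylsilyl) compound F5. Radical allylation with allylSnBu3 and Et3B/air gives the 1-allyl compound F6, the bridgehead radical keeping its configuration by necessity. Cross-metathesis with 2-methylbut-2-ene and RuCl2(=CHPh)(H2IMes)(PCy3) then gives 22; the lavandulyl group is not yet present, so no 1,1-disubstituted alkene is exposed to the catalyst.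

Step 20. The homoallylic triflate may ionise or lose triflic acid (the basic bridgehead anion can remove the allylic methine proton) faster than it is attacked at the β-branched carbon, which would return 23.
Fallback: the bond is made by carbonyl addition, setting out from 23 and 25 and returning at 27. Dess–Martin oxidation of 25 gives (S)-lavandulal F7. The C5 lithio derivative of 23 adds to it at −78 °C to give the β-hydroxy ketone F8. 1,1′-Thiocarbonyldiimidazole converts this into the imidazolyl thionocarbamate F9. Barton–McCombie reduction with Bu3SnH and AIBN, run at high stannane concentration so that hydrogen transfer outruns a 1,2-vinyl shift of the homoallylic radical, gives 27.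

Step 10. The C7 radical may add across the ring to the C2=C3 enol ether (a 5-exo mode) before it meets the stannane. Trapping may also be slow at the neopentyl centre, which favours premature reduction.
Fallback: the π bond is masked during the radical step, setting out from 13 and returning at 14. Methanol with a trace of pyridinium p-toluenesulfonate adds across the enol ether of 13 to give the C2 dimethyl ketal xanthate F10. The same radical allylation gives the 7-exo-allyl dimethyl ketal F11. Me3SiOTf with i-Pr2NEt then eliminates methanol, which can only regenerate the C2=C3 enol ether because C1 is a bridgehead, to give 14.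

Step 13. Hydrogen abstraction may also occur at the allylic CH2 of the side chain, or the enol ether double bond may be attacked by the peroxyl radical, so that over-oxidation erodes the material.
Fallback: a stoichiometric metal-oxo oxidant in place of the peroxyl radical chain, namely the complex of CrO3 with 3,5-dimethylpyrazole (hexavalent chromium) in CH2Cl2 at −20 °C, which attacks the electron-rich allylic position of the enol ether by a different mechanism. It sets out from 16 and returns at 18 with no new intermediate.

## Further compounds

F1 | step 5 | 3-(2,6-dimethoxycyclohexa-2,5-dien-1-yl)-3-methyl-1-(mesitylsulfonyl)butan-2-one | COC1=CCC=C(OC)C1C(C)(C)C(=O)CS(=O)(=O)c1c(C)cc(C)cc1C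
F2 | step 5 | 1-diazo-3-(2,6-dimethoxycyclohexa-2,5-dien-1-yl)-3-methyl-1-(mesitylsulfonyl)butan-2-one | COC1=CCC=C(OC)C1C(C)(C)C(=O)C(=[N+]=[N-])S(=O)(=O)c1c(C)cc(C)cc1C
F3 | step 5 | 6-(mesitylsulfonyl) derivative of cyclopropane 8 (target numbering) | COC1=CC[C@@H]2[C@]3(S(=O)(=O)c4c(C)cc(C)cc4C)C(=O)C(C)(C)[C@H]1[C@]23OC
F4 | step 5 | 6-(mesitylsulfonyl) derivative of dione 9 (C6 open) | [C@@H]12C(S(=O)(=O)c3c(C)cc(C)cc3C)C(=O)C(C)(C)[C@@H](C1=O)C(OC)=CC2
F5 | step 16 | 1-iodo-2-methoxy-8,8-dimethyl-7-exo-(3-methylbut-2-en-1-yl)-3,5-bis(trimethylsilyl)bicyclo[3.3.1]non-2-ene-4,9-dione | C[Si](C)(C)[C@@]12C[C@@H](CC=C(C)C)C(C)(C)[C@@](I)(C1=O)C(OC)=C([Si](C)(C)C)C2=O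
F6 | step 16 | 1-allyl-2-methoxy-8,8-dimethyl-7-exo-(3-methylbut-2-en-1-yl)-3,5-bis(trimethylsilyl)bicyclo[3.3.1]non-2-ene-4,9-dione | C[Si](C)(C)[C@@]12C[C@@H](CC=C(C)C)C(C)(C)[C@@](CC=C)(C1=O)C(OC)=C([Si](C)(C)C)C2=O
F7 | step 20 | (S)-lavandulal [(2S)-5-methyl-2-(prop-1-en-2-yl)hex-4-enal] | C=C(C)[C@H](CC=C(C)C)C=O
F8 | step 20 | β-hydroxy ketone from addition of the C5 anion of 23 to F7 (carbinol centre open) | C=C(C)[C@H](CC=C(C)C)C(O)[C@@]12C[C@@H](CC=C(C)C)C(C)(C)[C@@](CC=C(C)C)(C1=O)C(OC)=CC2=O
F9 | step 20 | O-imidazolylthiocarbonyl derivative of F8 | C=C(C)[C@H](CC=C(C)C)C(OC(=S)n1ccnc1)[C@@]12C[C@@H](CC=C(C)C)C(C)(C)[C@@](CC=C(C)C)(C1=O)C(OC)=CC2=O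
F10 | step 10 | C2 dimethyl ketal of xanthate 13 | [C@@H]12CC(OC(=S)SC)C(C)(C)[C@@H](C1O[Si](C)(C)C(C)(C)C)C(OC)(OC)CC2
F11 | step 10 | C2 dimethyl ketal of 14 (7-exo-allyl) | [C@@H]12C[C@@H](CC=C)C(C)(C)[C@@H](C1O[Si](C)(C)C(C)(C)C)C(OC)(OC)CC2
F0 | step 13 | none | none
A1 | alternative 1 | (1R,5R,7R)-3-benzoyl-2-hydroxy-8,8-dimethyl-1,7-diprenyl-5-lavandulylbicyclo[3.3.1]non-2-ene-4,9-dione (free enol of 29) | C=C(C)[C@H](CC=C(C)C)C[C@@]12C[C@@H](CC=C(C)C)C(C)(C)[C@@](CC=C(C)C)(C1=O)C(O)=C(C(=O)c1ccccc1)C2=O
A2 | alternative 1 | open-chain dimethyl malonate with C5 as malonate carbon, bearing the lavandulyl group and the chain C6–C7(prenyl)–C8(Me2)–C1(prenyl)–C2(=O)–C3H2–COPh (C1 open) | C=C(C)[C@H](CC=C(C)C)CC(C(=O)OC)(C(=O)OC)C[C@@H](CC=C(C)C)C(C)(C)C(CC=C(C)C)C(=O)CC(=O)c1ccccc1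
A3 | alternative 2 | C2-symmetric doubly prenylated bis(imide) malonate | COC(=O)C(C[C@@H](CC=C(C)C)C(=O)N1[C@H](Cc2ccccc2)COC1=O)(C[C@@H](CC=C(C)C)C(=O)N1[C@H](Cc2ccccc2)COC1=O)C(=O)OC
A4 | alternative 2 | unprenylated C2-symmetric bis(imide) malonate | COC(=O)C(CCC(=O)N1[C@H](Cc2ccccc2)COC1=O)(CCC(=O)N1[C@H](Cc2ccccc2)COC1=O)C(=O)OC
A5 | alternative 3 | ring A enol silane with the C7 acyl oxazolidinone | C1C[C@@H](C(=O)N2CCOC2=O)C(C)(C)C=C1O[Si](C)(C)C(C)(C)C
A6 | alternative 3 | tert-butyldimethyl[(4-methylpenta-1,3-dien-2-yl)oxy]silane | C=C(O[Si](C)(C)C(C)(C)C)C=C(C)C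
A7 | alternative 3 | 3-acryloyl-1,3-oxazolidin-2-one | C=CC(=O)N1CCOC1=O
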